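**Retrosynthetic overview**

1. The final γ-lactone is opened to a γ-hydroxy tert-butyl ester; its C5 carbinol comes from CBS reduction of an enone, and the enone from Fukuyama acylation of an (E)-alkenylzinc (C14 dienyne fragment) by a thioester.
2. The thioester comes from thiolysis of a temporary γ-lactone; the isocitrate ester comes from a lactone acid chloride and tri-tert-butyl (1S,2R)-isocitrate (L-malic acid, Fráter–Seebach alkylation).
3. The two carboxyls on the lactone are unveiled one after the other by two ozonolyses (silyl enol ether bond, then enoate bond) of a cis-fused bicyclic lactone cyclohexenone; this differentiates them and cuts out two ring carbons.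
4. Structural feature: the array CH2CO2H–C(OH)(CO2R)–C3H–C2(=O) of the target is the side chain plus ring carbons C1, C6, C2 and C3 of 4-hydroxyphenylacetic acid (C1 → carbinol carbon, C6 → ester carboxyl, C2 → lactone C3, C3 → lactone C2). Lactone C4 and C5 are the CH2 and the tether carbonyl of a malonate, and arene C4 and C5 are excised.
5. Ring order: the carbocycle is taken from the arene (dearomatized, step 2); the temporary γ-lactone is closed by the desymmetrizing Michael addition (step 5); the carbocycle is cleaved (steps 8 and 10); the temporary lactone is opened (step 14); the final γ-lactone is closed (step 22).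

Key step: step 5

Assumption: the epi-quinine-derived thiourea is taken to select the enone arm that gives the (3aS,7aS) lactone. This sense of induction is assigned by analogy; the pseudoenantiomeric epi-quinidine-derived catalyst is the alternative if the opposite arm reacts.

Remark: locants C3, C3a, C4 to C7 and C7a in the steps are those of the benzofuranone skeleton of the key-step product. CIP descriptors at the two ring-fusion carbons change along the route only because substituent priorities change.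

**Route**

Step 1
Reactants: 1 4-hydroxyphenylacetic acid
Product: 2 tert-butyl 2-(4-hydroxyphenyl)acetate
Conditions: Me2NCH(OtBu)2, toluene, 80 °C
Reagents that add atoms: N,N-dimethylformamide di-tert-butyl acetal, CN(C)C(OC(C)(C)C)OC(C)(C)C
Why: Acid-selective tert-butyl esterification by the formamide acetal alkylates the carboxylate and leaves the less acidic phenol free.

Step 2
Reactants: 2 tert-butyl 2-(4-hydroxyphenyl)acetate
Product: 3 tert-butyl 2-(1-hydroxy-4-oxocyclohexa-2,5-dien-1-yl)acetate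
Conditions: PhI(OAc)2, MeCN/H2O (3:1), 0 °C
Reagents that add atoms: water, O
Why: Oxidative dearomatization of a para-substituted phenol by the diacetoxyiodoarene, with water capturing the phenoxenium ion at the para carbon, should give the quinol, since the one-carbon ester arm is too short to lactonize.

Step 3
Reactants: 4 Meldrum's acid, 5 allyl alcohol
Product: 6 3-(allyloxy)-3-oxopropanoic acid
Conditions: toluene, reflux
Reagents that add atoms: none
Why: Thermal alcoholysis of Meldrum's acid opens the dioxanedione with loss of acetone and gives the malonic half ester.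

Step 4
Reactants: 3 tert-butyl 2-(1-hydroxy-4-oxocyclohexa-2,5-dien-1-yl)acetate, 6 3-(allyloxy)-3-oxopropanoic acid
Product: 7 allyl 1-(2-tert-butoxy-2-oxoethyl)-4-oxocyclohexa-2,5-dien-1-yl propanedioate
Conditions: DCC, CH2Cl2, 0 °C to rt, no amine base
Reagents that add atoms: none
Why: Carbodiimide esterification of a malonic half ester runs through an alkoxycarbonylketene that acylates even the tertiary quinol hydroxyl, and the amine-free medium avoids premature racemic cyclization.

Step 5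
Reactants: 7 allyl 1-(2-tert-butoxy-2-oxoethyl)-4-oxocyclohexa-2,5-dien-1-yl propanedioate
Product: 8 allyl (3R,3aS,7aS)-7a-(2-tert-butoxy-2-oxoethyl)-2,5-dioxo-2,3,3a,4,5,7a-hexahydro-1-benzofuran-3-carboxylate
Conditions: 9-amino-9-deoxy-epi-quinine N-[3,5-bis(trifluoromethyl)phenyl]thiourea (10 mol %), toluene, −20 °C
Reagents that add atoms: none
Why: The quinuclidine nitrogen deprotonates the malonate CH2 while the thiourea NH groups hydrogen-bond the dienone carbonyl, the bound enolate carbon adds to one β-carbon of the cross-conjugated dienone, and the ring enolate is then protonated at C4 (intramolecular Michael addition). The closest known reaction type is the cinchona-derived bifunctional-catalyst desymmetrization of 4,4-disubstituted cyclohexa-2,5-dienones carrying a tethered malonate or other active-methylene nucleophile, quinol malonates included. The γ-lactone closes in the 5-exo-trig mode, and the short O–C(=O) tether can reach the β-carbon only from the face that bears the carbinol oxygen, so the ring fusion must be cis. C7a is stereogenic only because one of the two enantiotopic enone arms is consumed, so its configuration is set by the catalyst's choice of arm; C3a follows from the same event through the cis fusion; C3 settles by enolization and is erased in step 6. The step needs enantiotopic-arm selectivity from the catalyst alone, because the mirror plane of the substrate makes both arms constitutionally identical and the tether allows only the 1,4-addition that gives the cis-fused five-membered lactone.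

Step 6
Reactants: 8 allyl (3R,3aS,7aS)-7a-(2-tert-butoxy-2-oxoethyl)-2,5-dioxo-2,3,3a,4,5,7a-hexahydro-1-benzofuran-3-carboxylate
Product: 10 tert-butyl 2-[(3aS,7aR)-2,5-dioxo-2,3,3a,4,5,7a-hexahydro-1-benzofuran-7a-yl]acetate, via malonic half acid 9 (not isolated)
Conditions: Pd(PPh3)4 (3 mol %), morpholine, THF, rt; aq. KHSO4 wash; toluene, 90 °C
Reagents that add atoms: none
Why: Tsuji–Trost deallylation by zerovalent palladium with morpholine as allyl acceptor frees the lactone malonic half acid, which should lose CO2 on heating (malonic-type decarboxylation) and so erase C3 while C3a and C7a stay untouched.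

Step 7
Reactants: 10 tert-butyl 2-[(3aS,7aR)-2,5-dioxo-2,3,3a,4,5,7a-hexahydro-1-benzofuran-7a-yl]acetate
Product: 11 tert-butyl 2-[(3aR,7aS)-5-(tert-butyldimethylsilyloxy)-2-oxo-2,3,3a,7a-tetrahydro-1-benzofuran-7a-yl]acetate
Conditions: TBSOTf, Et3N, CH2Cl2, −78 to 0 °C; used crude
Reagents that add atoms: tert-butyldimethylsilyl triflate, CC(C)(C)[Si](C)(C)OS(=O)(=O)C(F)(F)F
Why: Soft enolization–silylation of the enone at its only enolizable position (C4, because C7a is quaternary) should give the cross-conjugated 2-silyloxy diene.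

Step 8
Reactants: 11 tert-butyl 2-[(3aR,7aS)-5-(tert-butyldimethylsilyloxy)-2-oxo-2,3,3a,7a-tetrahydro-1-benzofuran-7a-yl]acetate
Product: 13 (2S,3S)-2-(2-tert-butoxy-2-oxoethyl)-2-[(Z)-2-carboxyethenyl]-5-oxooxolane-3-carboxylic acid, via aldehyde silyl ester 12 (not isolated)
Conditions: O3 (about 1 equiv, titrated CH2Cl2 solution), CH2Cl2, −78 °C; Me2S; then NaClO2, NaH2PO4, 2-methyl-2-butene, t-BuOH/H2O, 0 °C
Reagents that add atoms: ozone, [O-][O+]=O; sodium chlorite, [Na+].[O-]Cl=O
Why: Selective ozonolysis of the electron-rich silyl enol ether C4=C5 bond, which reacts far faster than the remaining cis-alkene, gives the C4 aldehyde and the C5 silyl ester, and buffered Pinnick oxidation then takes the aldehyde to the acid without base that could eliminate the β-acyloxy group while the silyl ester hydrolyses.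

Step 9
Reactants: 13 (2S,3S)-2-(2-tert-butoxy-2-oxoethyl)-2-[(Z)-2-carboxyethenyl]-5-oxooxolane-3-carboxylic acid
Product: 14 tert-butyl (2S,3S)-2-(2-tert-butoxy-2-oxoethyl)-2-[(Z)-3-tert-butoxy-3-oxoprop-1-enyl]-5-oxooxolane-3-carboxylate
Conditions: O-tert-butyl-N,N'-diisopropylisourea (excess), CH2Cl2, rt
Reagents that add atoms: O-tert-butyl-N,N'-diisopropylisourea, CC(C)N=C(OC(C)(C)C)NC(C)C
Why: The O-alkylisourea transfers tert-butyl only to carboxylic acids (acid-promoted O-alkylation), so both acids are esterified under neutral conditions that leave the lactone and the Z-alkene alone.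

Step 10
Reactants: 14 tert-butyl (2S,3S)-2-(2-tert-butoxy-2-oxoethyl)-2-[(Z)-3-tert-butoxy-3-oxoprop-1-enyl]-5-oxooxolane-3-carboxylate
Product: 16 (2R,3S)-3-(tert-butoxycarbonyl)-2-(2-tert-butoxy-2-oxoethyl)-5-oxooxolane-2-carboxylic acid, via aldehyde 15 (not isolated)
Conditions: O3, CH2Cl2, −78 °C; Me2S; then NaClO2, NaH2PO4, 2-methyl-2-butene, t-BuOH/H2O, 0 °C to rt
Reagents that add atoms: ozone, [O-][O+]=O; sodium chlorite, [Na+].[O-]Cl=O
Why: Ozonolysis of the enoate C=C bond removes the two-carbon glyoxylate unit and leaves a non-enolizable aldehyde on the quaternary carbon, which Pinnick oxidation converts into what is now the only free carboxyl.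

Step 11
Reactants: 17 L-malic acid
Product: 18 di-tert-butyl (S)-malate
Conditions: O-tert-butyl-N,N'-diisopropylisourea, THF/CH2Cl2, rt
Reagents that add atoms: O-tert-butyl-N,N'-diisopropylisourea, CC(C)N=C(OC(C)(C)C)NC(C)C
Why: Acid-selective tert-butyl esterification by the isourea leaves the secondary hydroxyl free and does not touch the stereocentre.

Step 12
Reactants: 18 di-tert-butyl (S)-malate, 19 tert-butyl bromoacetate
Product: 20 tri-tert-butyl (1S,2R)-1-hydroxypropane-1,2,3-tricarboxylate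
Conditions: LiN(SiMe3)2 (2.2 equiv), THF, −78 °C; then 19, −78 to −40 °C; cold NH4Cl quench
Reagents that add atoms: none
Why: In this Fráter–Seebach alkylation the chelated lithium alkoxide–enolate is alkylated on the face anti to the alkoxide, which should set the new centre as R (anti to the C–O bond) while the carbinol centre is retained.

Step 13
Reactants: 16 (2R,3S)-3-(tert-butoxycarbonyl)-2-(2-tert-butoxy-2-oxoethyl)-5-oxooxolane-2-carboxylic acid, 20 tri-tert-butyl (1S,2R)-1-hydroxypropane-1,2,3-tricarboxylate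
Product: 22 tri-tert-butyl (1S,2R)-1-{[(2R,3S)-3-(tert-butoxycarbonyl)-2-(2-tert-butoxy-2-oxoethyl)-5-oxooxolane-2-carbonyl]oxy}propane-1,2,3-tricarboxylate, via acid chloride 21 (not isolated)
Conditions: 1-chloro-N,N,2-trimethylprop-1-en-1-amine, CH2Cl2, 0 °C; then 20, pyridine, DMAP (cat.), CH2Cl2, 0 °C to rt
Reagents that add atoms: 1-chloro-N,N,2-trimethylprop-1-en-1-amine, CC(C)=C(Cl)N(C)C (supplies the chlorine of 21 only)
Why: The neutral α-chloroenamine converts the hindered α-acyloxy acid into its chloride, a close analogue of camphanic chloride, and DMAP-catalysed acylation of the secondary hydroxyl then forms the ester without touching tert-butyl esters or the stereocentres.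

Step 14
Reactants: 22 tri-tert-butyl (1S,2R)-1-{[(2R,3S)-3-(tert-butoxycarbonyl)-2-(2-tert-butoxy-2-oxoethyl)-5-oxooxolane-2-carbonyl]oxy}propane-1,2,3-tricarboxylate
Product: 23 tri-tert-butyl (1S,2R)-1-{[(2R,3S)-3-(tert-butoxycarbonyl)-2-(2-tert-butoxy-2-oxoethyl)-5-(ethylsulfanyl)-2-hydroxy-5-oxopentanoyl]oxy}propane-1,2,3-tricarboxylate
Conditions: Me3Al, EtSH, CH2Cl2, 0 °C; aq. potassium sodium tartrate; used at once
Reagents that add atoms: ethanethiol, CCS
Why: Aluminium thiolate thiolysis opens the unhindered, strained γ-lactone carbonyl, driven by the Al–O bond, while the tert-butyl esters and the ester on the quaternary carbon are too hindered to react.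

Step 15
Reactants: 23 tri-tert-butyl (1S,2R)-1-{[(2R,3S)-3-(tert-butoxycarbonyl)-2-(2-tert-butoxy-2-oxoethyl)-5-(ethylsulfanyl)-2-hydroxy-5-oxopentanoyl]oxy}propane-1,2,3-tricarboxylate
Product: 24 tri-tert-butyl (1S,2R)-1-{[(2R,3S)-3-(tert-butoxycarbonyl)-2-(2-tert-butoxy-2-oxoethyl)-5-(ethylsulfanyl)-5-oxo-2-(triethylsilyloxy)pentanoyl]oxy}propane-1,2,3-tricarboxylate
Conditions: Et3SiOTf, 2,6-lutidine, CH2Cl2, −78 °C
Reagents that add atoms: triethylsilyl triflate, CC[Si](CC)(CC)OS(=O)(=O)C(F)(F)F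
Why: Silyl triflate silylation caps the tertiary hydroxyl, which blocks relactonization onto the thioester and later hemiketal formation with the ketone.

Step 16
Reactants: 25 (Z)-non-3-en-1-ol
Product: 26 (Z)-1-iodonon-3-ene
Conditions: I2, PPh3, imidazole, CH2Cl2, 0 °C
Reagents that add atoms: iodine, II
Why: Appel-type iodination proceeds by SN2 displacement of the alkoxyphosphonium at the primary carbon and leaves the Z-alkene unchanged.

Step 17
Reactants: 26 (Z)-1-iodonon-3-ene
Product: 27 [(Z)-non-3-en-1-yl]triphenylphosphonium iodide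
Conditions: PPh3, MeCN, reflux
Reagents that add atoms: triphenylphosphine, c1ccc(cc1)P(c1ccccc1)c1ccccc1
Why: SN2 quaternization of triphenylphosphine by the primary iodide gives the Wittig salt.

Step 18
Reactants: 28 pent-4-yn-1-ol
Product: 29 pent-4-ynal
Conditions: PhI(OAc)2, TEMPO (10 mol %), CH2Cl2, rt; used as a solution
Reagents that add atoms: none
Why: TEMPO-catalysed oxidation through the oxoammonium ion stops at the aldehyde and does not touch the terminal alkyne.

Step 19
Reactants: 27 [(Z)-non-3-en-1-yl]triphenylphosphonium iodide, 29 pent-4-ynal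
Product: 31 (5Z,8Z)-tetradeca-5,8-dien-1-yne, via phosphorus ylide 30 (not isolated)
Conditions: NaN(SiMe3)2, THF, −78 °C; then 29, −78 °C to rt
Reagents that add atoms: none
Why: Wittig olefination with a non-stabilized ylide under lithium-free conditions should give the Z-alkene through the kinetically favoured cis-oxaphosphetane.

Step 20
Reactants: 24 tri-tert-butyl (1S,2R)-1-{[(2R,3S)-3-(tert-butoxycarbonyl)-2-(2-tert-butoxy-2-oxoethyl)-5-(ethylsulfanyl)-5-oxo-2-(triethylsilyloxy)pentanoyl]oxy}propane-1,2,3-tricarboxylate, 31 (5Z,8Z)-tetradeca-5,8-dien-1-yne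
Product: 34 tri-tert-butyl (1S,2R)-1-{[(2R,3S,6E,10Z,13Z)-3-(tert-butoxycarbonyl)-2-(2-tert-butoxy-2-oxoethyl)-5-oxo-2-(triethylsilyloxy)nonadeca-6,10,13-trienoyl]oxy}propane-1,2,3-tricarboxylate, via alkenylzirconocene chloride 32 (not isolated), via alkenylzinc chloride 33 (not isolated)
Conditions: 31, Cp2Zr(H)Cl, THF, rt; ZnCl2, 0 °C; then 24, PdCl2(PPh3)2 (5 mol %), THF/toluene, rt
Reagents that add atoms: Cp2Zr(H)Cl, [H][Zr](Cl)(C1C=CC=C1)C1C=CC=C1 (metal of 32 only); zinc chloride, Cl[Zn]Cl (metal of 33 only)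
Why: syn-Hydrozirconation of the terminal alkyne, which is faster than that of the internal alkenes, gives the (E)-alkenyl metal, and after Zr-to-Zn transmetalation the Fukuyama coupling (palladium-catalysed acylation of an organozinc by a thioester) should give the enone without touching the esters.

Step 21
Reactants: 34 tri-tert-butyl (1S,2R)-1-{[(2R,3S,6E,10Z,13Z)-3-(tert-butoxycarbonyl)-2-(2-tert-butoxy-2-oxoethyl)-5-oxo-2-(triethylsilyloxy)nonadeca-6,10,13-trienoyl]oxy}propane-1,2,3-tricarboxylate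
Product: 35 tri-tert-butyl (1S,2R)-1-{[(2R,3S,5S,6E,10Z,13Z)-3-(tert-butoxycarbonyl)-2-(2-tert-butoxy-2-oxoethyl)-5-hydroxy-2-(triethylsilyloxy)nonadeca-6,10,13-trienoyl]oxy}propane-1,2,3-tricarboxylate
Conditions: (R)-2-methyl-CBS-oxazaborolidine (20 mol %), catecholborane, toluene, −78 °C; pH 7 buffer work-up
Reagents that add atoms: none
Why: In this Corey–Bakshi–Shibata reduction the alkenyl group acts as the larger ketone substituent, so the (R)-oxazaborolidine–catecholborane complex should deliver hydride to the face that gives the 5S alcohol, and catecholborane at −78 °C neither hydroborates the alkenes nor reduces the enone 1,4.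

Step 22
Reactants: 35 tri-tert-butyl (1S,2R)-1-{[(2R,3S,5S,6E,10Z,13Z)-3-(tert-butoxycarbonyl)-2-(2-tert-butoxy-2-oxoethyl)-5-hydroxy-2-(triethylsilyloxy)nonadeca-6,10,13-trienoyl]oxy}propane-1,2,3-tricarboxylate
Product: 36 (1S,2R)-1-{[(2R)-3-carboxy-2-hydroxy-2-{(3S,5S)-2-oxo-5-[(1E,5Z,8Z)-tetradeca-1,5,8-trien-1-yl]oxolan-3-yl}propanoyl]oxy}propane-1,2,3-tricarboxylic acid (CNP0327249.2)
Conditions: CF3CO2H/CH2Cl2 (1:3), 0 °C to rt; evaporation; reverse-phase chromatography
Reagents that add atoms: none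
Why: Acidolysis cleaves the five tert-butyl esters and the silyl ether, and the γ-hydroxy ester or acid closes 5-exo to the γ-lactone under the same acid catalysis, the five-membered lactone being favoured over the six-membered alternative and no stereocentre being touched.

**Compound list**

1 | 4-hydroxyphenylacetic acid | OC(=O)Cc1ccc(O)cc1 | starting material
2 | tert-butyl 2-(4-hydroxyphenyl)acetate | CC(C)(C)OC(=O)Cc1ccc(O)cc1 | intermediate
3 | tert-butyl 2-(1-hydroxy-4-oxocyclohexa-2,5-dien-1-yl)acetate | CC(C)(C)OC(=O)CC1(O)C=CC(=O)C=C1 | intermediate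
4 | Meldrum's acid (2,2-dimethyl-1,3-dioxane-4,6-dione) | CC1(C)OC(=O)CC(=O)O1 | starting material
5 | allyl alcohol | C=CCO | starting material
6 | 3-(allyloxy)-3-oxopropanoic acid | OC(=O)CC(=O)OCC=C | intermediate
7 | allyl 1-(2-tert-butoxy-2-oxoethyl)-4-oxocyclohexa-2,5-dien-1-yl propanedioate (achiral) | CC(C)(C)OC(=O)CC1(OC(=O)CC(=O)OCC=C)C=CC(=O)C=C1 | intermediate
8 | allyl (3R,3aS,7aS)-7a-(2-tert-butoxy-2-oxoethyl)-2,5-dioxo-2,3,3a,4,5,7a-hexahydro-1-benzofuran-3-carboxylate (cis-fused; C3 epimerizable) | C=CCOC(=O)[C@H]1[C@H]2[C@](OC1=O)(CC(=O)OC(C)(C)C)C=CC(=O)C2 | intermediate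
9 | (3R,3aS,7aS)-7a-(2-tert-butoxy-2-oxoethyl)-2,5-dioxo-2,3,3a,4,5,7a-hexahydro-1-benzofuran-3-carboxylic acid | OC(=O)[C@H]1[C@H]2[C@](OC1=O)(CC(=O)OC(C)(C)C)C=CC(=O)C2 | intermediate
10 | tert-butyl 2-[(3aS,7aR)-2,5-dioxo-2,3,3a,4,5,7a-hexahydro-1-benzofuran-7a-yl]acetate | O=C1C[C@H]2[C@](O1)(CC(=O)OC(C)(C)C)C=CC(=O)C2 | intermediate
11 | tert-butyl 2-[(3aR,7aS)-5-(tert-butyldimethylsilyloxy)-2-oxo-2,3,3a,7a-tetrahydro-1-benzofuran-7a-yl]acetate | O=C1C[C@H]2[C@](O1)(CC(=O)OC(C)(C)C)C=CC(O[Si](C)(C)C(C)(C)C)=C2 | intermediate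
12 | tert-butyldimethylsilyl (2Z)-3-[(2S,3S)-2-(2-tert-butoxy-2-oxoethyl)-3-formyl-5-oxooxolan-2-yl]prop-2-enoate | O=C1C[C@H](C=O)[C@](O1)(CC(=O)OC(C)(C)C)/C=C\C(=O)O[Si](C)(C)C(C)(C)C | intermediate
13 | (2S,3S)-2-(2-tert-butoxy-2-oxoethyl)-2-[(Z)-2-carboxyethenyl]-5-oxooxolane-3-carboxylic acid | O=C1C[C@H](C(=O)O)[C@](O1)(CC(=O)OC(C)(C)C)/C=C\C(=O)O | intermediate
14 | tert-butyl (2S,3S)-2-(2-tert-butoxy-2-oxoethyl)-2-[(Z)-3-tert-butoxy-3-oxoprop-1-enyl]-5-oxooxolane-3-carboxylate | O=C1C[C@H](C(=O)OC(C)(C)C)[C@](O1)(CC(=O)OC(C)(C)C)/C=C\C(=O)OC(C)(C)C | intermediate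
15 | tert-butyl (2R,3S)-2-(2-tert-butoxy-2-oxoethyl)-2-formyl-5-oxooxolane-3-carboxylate | O=C1C[C@H](C(=O)OC(C)(C)C)[C@](O1)(CC(=O)OC(C)(C)C)C=O | intermediate
16 | (2R,3S)-3-(tert-butoxycarbonyl)-2-(2-tert-butoxy-2-oxoethyl)-5-oxooxolane-2-carboxylic acid | O=C1C[C@H](C(=O)OC(C)(C)C)[C@](O1)(CC(=O)OC(C)(C)C)C(=O)O | intermediate
17 | L-malic acid | O[C@@H](CC(=O)O)C(=O)O | starting material
18 | di-tert-butyl (S)-malate | O[C@@H](CC(=O)OC(C)(C)C)C(=O)OC(C)(C)C | intermediate
19 | tert-butyl bromoacetate | BrCC(=O)OC(C)(C)C | starting material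
20 | tri-tert-butyl (1S,2R)-1-hydroxypropane-1,2,3-tricarboxylate | O[C@H](C(=O)OC(C)(C)C)[C@@H](CC(=O)OC(C)(C)C)C(=O)OC(C)(C)C | intermediate
21 | tert-butyl (2R,3S)-2-(2-tert-butoxy-2-oxoethyl)-2-(chlorocarbonyl)-5-oxooxolane-3-carboxylate | O=C1C[C@H](C(=O)OC(C)(C)C)[C@](O1)(CC(=O)OC(C)(C)C)C(Cl)=O | intermediate
22 | tri-tert-butyl (1S,2R)-1-{[(2R,3S)-3-(tert-butoxycarbonyl)-2-(2-tert-butoxy-2-oxoethyl)-5-oxooxolane-2-carbonyl]oxy}propane-1,2,3-tricarboxylate | O=C1C[C@H](C(=O)OC(C)(C)C)[C@](O1)(CC(=O)OC(C)(C)C)C(=O)O[C@H](C(=O)OC(C)(C)C)[C@@H](CC(=O)OC(C)(C)C)C(=O)OC(C)(C)C | intermediate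
23 | tri-tert-butyl (1S,2R)-1-{[(2R,3S)-3-(tert-butoxycarbonyl)-2-(2-tert-butoxy-2-oxoethyl)-5-(ethylsulfanyl)-2-hydroxy-5-oxopentanoyl]oxy}propane-1,2,3-tricarboxylate | CCSC(=O)C[C@H](C(=O)OC(C)(C)C)[C@](O)(CC(=O)OC(C)(C)C)C(=O)O[C@H](C(=O)OC(C)(C)C)[C@@H](CC(=O)OC(C)(C)C)C(=O)OC(C)(C)C | intermediate
24 | tri-tert-butyl (1S,2R)-1-{[(2R,3S)-3-(tert-butoxycarbonyl)-2-(2-tert-butoxy-2-oxoethyl)-5-(ethylsulfanyl)-5-oxo-2-(triethylsilyloxy)pentanoyl]oxy}propane-1,2,3-tricarboxylate | CCSC(=O)C[C@H](C(=O)OC(C)(C)C)[C@](O[Si](CC)(CC)CC)(CC(=O)OC(C)(C)C)C(=O)O[C@H](C(=O)OC(C)(C)C)[C@@H](CC(=O)OC(C)(C)C)C(=O)OC(C)(C)C | intermediate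
25 | (Z)-non-3-en-1-ol | CCCCC/C=C\CCO | starting material
26 | (Z)-1-iodonon-3-ene | CCCCC/C=C\CCI | intermediate
27 | [(Z)-non-3-en-1-yl]triphenylphosphonium iodide | CCCCC/C=C\CC[P+](c1ccccc1)(c1ccccc1)c1ccccc1.[I-] | intermediate
28 | pent-4-yn-1-ol | C#CCCCO | starting material
29 | pent-4-ynal | C#CCCC=O | intermediate
30 | [(Z)-non-3-en-1-ylidene]triphenylphosphorane | CCCCC/C=C\CC=P(c1ccccc1)(c1ccccc1)c1ccccc1 | intermediate
31 | (5Z,8Z)-tetradeca-5,8-dien-1-yne | CCCCC/C=C\C/C=C\CCC#C | intermediate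
32 | chlorobis(cyclopentadienyl)[(1E,5Z,8Z)-tetradeca-1,5,8-trien-1-yl]zirconium | CCCCC/C=C\C/C=C\CC/C=C/[Zr](Cl)(C1C=CC=C1)C1C=CC=C1 | intermediate
33 | chloro[(1E,5Z,8Z)-tetradeca-1,5,8-trien-1-yl]zinc | CCCCC/C=C\C/C=C\CC/C=C/[Zn]Cl | intermediate
34 | tri-tert-butyl (1S,2R)-1-{[(2R,3S,6E,10Z,13Z)-3-(tert-butoxycarbonyl)-2-(2-tert-butoxy-2-oxoethyl)-5-oxo-2-(triethylsilyloxy)nonadeca-6,10,13-trienoyl]oxy}propane-1,2,3-tricarboxylate | CCCCC/C=C\C/C=C\CC/C=C/C(=O)C[C@H](C(=O)OC(C)(C)C)[C@](O[Si](CC)(CC)CC)(CC(=O)OC(C)(C)C)C(=O)O[C@H](C(=O)OC(C)(C)C)[C@@H](CC(=O)OC(C)(C)C)C(=O)OC(C)(C)C | intermediate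
35 | tri-tert-butyl (1S,2R)-1-{[(2R,3S,5S,6E,10Z,13Z)-3-(tert-butoxycarbonyl)-2-(2-tert-butoxy-2-oxoethyl)-5-hydroxy-2-(triethylsilyloxy)nonadeca-6,10,13-trienoyl]oxy}propane-1,2,3-tricarboxylate | CCCCC/C=C\C/C=C\CC/C=C/[C@@H](O)C[C@H](C(=O)OC(C)(C)C)[C@](O[Si](CC)(CC)CC)(CC(=O)OC(C)(C)C)C(=O)O[C@H](C(=O)OC(C)(C)C)[C@@H](CC(=O)OC(C)(C)C)C(=O)OC(C)(C)C | intermediate
36 | (1S,2R)-1-{[(2R)-3-carboxy-2-hydroxy-2-{(3S,5S)-2-oxo-5-[(1E,5Z,8Z)-tetradeca-1,5,8-trien-1-yl]oxolan-3-yl}propanoyl]oxy}propane-1,2,3-tricarboxylic acid | CCCCC/C=C\C/C=C\CC/C=C/[C@@H]1C[C@@H]([C@](O)(CC(=O)O)C(=O)O[C@H](C(=O)O)[C@@H](CC(=O)O)C(=O)O)C(=O)O1 | target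

**Step count and risks**

Total step count: 22.
Longest linear sequence: 15 steps from 1 (steps 1, 2, 4 to 10, 13 to 15, 20 to 22).

Steps most likely to fail:

1. Step 5. The catalyst may discriminate poorly between the two enantiotopic enone arms, or an uncatalysed background cyclization may compete, so that the lactone forms with low enantiomeric purity. Fallback by resolution through the isocitrate ester, from 7 back to 22: cyclization of 7 with Cs2CO3 in MeCN gives 8 as the racemate, that is together with its mirror image ent-8 F1. Steps 6 to 10 are run unchanged on the racemate and carry along the mirror-image half acid ent-9 F2, ketone ent-10 F3, silyl dienol ether ent-11 F4, aldehyde silyl ester ent-12 F5, diacid ent-13 F6, triester ent-14 F7, aldehyde ent-15 F8 and acid ent-16 F9. Step 13, through the acid chloride ent-21 F10 and enantiopure 20, then gives 22 together with the diastereomeric (2S,3R)-oxolane ester F11. The two esters differ at adjacent stereocentres and should separate on silica, and the route continues from 22.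

2. Step 8. Ozone may also cleave the C6=C7 alkene before the enol ether is consumed, which would destroy the differentiation of the two carboxyls. Fallback by dihydroxylation and hydroxy ketone cleavage, from 11 back to 13: OsO4 (cat.) with N-methylmorpholine N-oxide in acetone/water oxidizes only the electron-rich enol ether bond and, after loss of the silanol, gives the 4-hydroxy ketone F12 as a mixture of C4 epimers. NaIO4 in THF/water cleaves this α-hydroxy ketone to the aldehyde acid F13, and the Pinnick oxidation of step 8 then gives 13.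

3. Step 21. Hydride delivery may show poor facial selectivity because the β-branched CH2 substituent competes in size with the alkenyl group. Fallback by asymmetric alkenylation of an aldehyde, from 24 back to 35, bypassing 34: Fukuyama reduction of 24 (Et3SiH, Pd/C, acetone, rt) gives the aldehyde F14. Hydroboration of 31 with dicyclohexylborane gives the (E)-alkenylborane F15, and boron-to-zinc exchange with Et2Zn gives the alkenyl(ethyl)zinc F16. F16 adds to F14 in the presence of a catalytic enantiopure amino alcohol ligand such as 3-exo-morpholinoisoborneol (Oppolzer-type asymmetric alkenylzinc addition), with the ligand enantiomer chosen to give the 5S carbinol 35.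

**Further compounds**

F1 | step 5 | ent-8, allyl (3S,3aR,7aR)-7a-(2-tert-butoxy-2-oxoethyl)-2,5-dioxo-2,3,3a,4,5,7a-hexahydro-1-benzofuran-3-carboxylate | C=CCOC(=O)[C@@H]1[C@@H]2[C@@](OC1=O)(CC(=O)OC(C)(C)C)C=CC(=O)C2
F2 | step 5 | ent-9, mirror image of the malonic half acid 9 | OC(=O)[C@@H]1[C@@H]2[C@@](OC1=O)(CC(=O)OC(C)(C)C)C=CC(=O)C2
F3 | step 5 | ent-10, tert-butyl 2-[(3aR,7aS)-2,5-dioxo-2,3,3a,4,5,7a-hexahydro-1-benzofuran-7a-yl]acetate | O=C1C[C@@H]2[C@@](O1)(CC(=O)OC(C)(C)C)C=CC(=O)C2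
F4 | step 5 | ent-11, mirror image of the silyl dienol ether 11 | O=C1C[C@@H]2[C@@](O1)(CC(=O)OC(C)(C)C)C=CC(O[Si](C)(C)C(C)(C)C)=C2
F5 | step 5 | ent-12, mirror image of the aldehyde silyl ester 12 | O=C1C[C@@H](C=O)[C@@](O1)(CC(=O)OC(C)(C)C)/C=C\C(=O)O[Si](C)(C)C(C)(C)C
F6 | step 5 | ent-13, (2R,3R)-2-(2-tert-butoxy-2-oxoethyl)-2-[(Z)-2-carboxyethenyl]-5-oxooxolane-3-carboxylic acid | O=C1C[C@@H](C(=O)O)[C@@](O1)(CC(=O)OC(C)(C)C)/C=C\C(=O)O
F7 | step 5 | ent-14, mirror image of the triester 14 | O=C1C[C@@H](C(=O)OC(C)(C)C)[C@@](O1)(CC(=O)OC(C)(C)C)/C=C\C(=O)OC(C)(C)C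
F8 | step 5 | ent-15, mirror image of the aldehyde 15 | O=C1C[C@@H](C(=O)OC(C)(C)C)[C@@](O1)(CC(=O)OC(C)(C)C)C=O
F9 | step 5 | ent-16, (2S,3R)-3-(tert-butoxycarbonyl)-2-(2-tert-butoxy-2-oxoethyl)-5-oxooxolane-2-carboxylic acid | O=C1C[C@@H](C(=O)OC(C)(C)C)[C@@](O1)(CC(=O)OC(C)(C)C)C(=O)O
F10 | step 5 | ent-21, mirror image of the acid chloride 21 | O=C1C[C@@H](C(=O)OC(C)(C)C)[C@@](O1)(CC(=O)OC(C)(C)C)C(Cl)=O
F11 | step 5 | tri-tert-butyl (1S,2R)-1-{[(2S,3R)-3-(tert-butoxycarbonyl)-2-(2-tert-butoxy-2-oxoethyl)-5-oxooxolane-2-carbonyl]oxy}propane-1,2,3-tricarboxylate (diastereomer of 22) | O=C1C[C@@H](C(=O)OC(C)(C)C)[C@@](O1)(CC(=O)OC(C)(C)C)C(=O)O[C@H](C(=O)OC(C)(C)C)[C@@H](CC(=O)OC(C)(C)C)C(=O)OC(C)(C)C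
F12 | step 8 | 4-hydroxy derivative of 10, tert-butyl 2-(4-hydroxy-2,5-dioxo-2,3,3a,4,5,7a-hexahydro-1-benzofuran-7a-yl)acetate (ring fusion as in 10, both C4 epimers) | O=C1C[C@H]2[C@](O1)(CC(=O)OC(C)(C)C)C=CC(=O)C2O
F13 | step 8 | (2Z)-3-[(2S,3S)-2-(2-tert-butoxy-2-oxoethyl)-3-formyl-5-oxooxolan-2-yl]prop-2-enoic acid | O=C1C[C@H](C=O)[C@](O1)(CC(=O)OC(C)(C)C)/C=C\C(=O)O
F14 | step 21 | tri-tert-butyl (1S,2R)-1-{[(2R,3S)-3-(tert-butoxycarbonyl)-2-(2-tert-butoxy-2-oxoethyl)-5-oxo-2-(triethylsilyloxy)pentanoyl]oxy}propane-1,2,3-tricarboxylate (aldehyde) | O=CC[C@H](C(=O)OC(C)(C)C)[C@](O[Si](CC)(CC)CC)(CC(=O)OC(C)(C)C)C(=O)O[C@H](C(=O)OC(C)(C)C)[C@@H](CC(=O)OC(C)(C)C)C(=O)OC(C)(C)C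
F15 | step 21 | dicyclohexyl[(1E,5Z,8Z)-tetradeca-1,5,8-trien-1-yl]borane | CCCCC/C=C\C/C=C\CC/C=C/B(C1CCCCC1)C1CCCCC1
F16 | step 21 | ethyl[(1E,5Z,8Z)-tetradeca-1,5,8-trien-1-yl]zinc | CCCCC/C=C\C/C=C\CC/C=C/[Zn]CC
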